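The runs stem from a simulated flask from invented constants; noise was put on by code.

A solution saturated at 17 mM cannot turn 0.050 M of substrate into target on a single filling, if one gas goes per substrate: that filling covers a third of the charge.

in all of them: gas phase 17 mM (held)
- blue: substrate 0.025 M; run made earlier
- flask: substrate 0.050 M; time 50 h

- blue (time / h: target / %, substrate / %): 0.417: 0, 99.4; 0.667: 0.5, 100.1; 1.00: 0.5, 100.2; 1.33: 1.8, 98.9; 2.00: 3.0, 97.5; 3.00: 3.9, 96.1; 5.00: 6.9, 93.4

(scatter of a reading: 0.5 percentage points)

- at the start none of the gas phase is in solution

- target at 50 h, in percent of the substrate charged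
- concentration of dissolved gas in solution at 50 h, in percent of saturation

Yet the blue run's loss of substrate, carried forward, seems to break this limit. Its fraction-left constant, minus the logarithm of the fraction left divided by the time 0.0137 h⁻¹, is a reading from 93.4% at 5.00 h. It carries the scatter of 0.5 percentage points. Carried to the flask, it leaves 50.5% of the substrate at 50 h by this reckoning, so half is reckoned to react. That asks 24.7 mM of gas, more than 17 mM. The clash goes once dissolved gas is seen as a flow: the gas phase is held and refills the solution. With steady [dissolved gas], the substrate step is pseudo-first-order, and the fraction left follows the constant. That the charge leaves this constant unchanged is an assumption, since one charge has been run.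

The forecast gives 50% target and 99% of saturation, holding that “The liquid therefore stays essentially saturated”.

The flask gives 57.9% target and 37.3% of saturation, with 39% of the substrate left.

    gas phase ⇌ dissolved gas, rate k1*(csat - [dissolved gas]) (kL = 0.223 h⁻¹)
    substrate + dissolved gas → target (k = 3.22 L mol⁻¹ h⁻¹)
    dissolved gas + target → over-reacted product (k = 0.339 L mol⁻¹ h⁻¹)
    2 dissolved gas → homo dimer (k = 18.7 L mol⁻¹ h⁻¹)
    dissolved gas → decomposed reagent (k = 0.0647 h⁻¹)

The flask's constant is therefore 0.0190 h⁻¹, and divided by the target step's 3.22 L mol⁻¹ h⁻¹ it gives an average [dissolved gas] of 5.90 mM. Read at 12 h, the same flask should keep 79.6% by this constant, and it holds 82%. At 50.0 h, the flask's dissolved gas goes to homo dimer 3.8 times as fast as to target. Supply and use then stand level, at a ratio of 1.00, with [dissolved gas] at 0.00634 M.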